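**Plan**

1. Locants: ring A C1(OAc)–C2–C3–C4(Me2)–C5–C10; cyclopentane C5–C6(OH)–C8–C9–C10; lactone C7(=O)–O–C20H2 from C8 to C10; ring C C8–C9–C11(OH)–C12–C13–C14; acrylate C17=C16(C15O2Me) on C13.
2. Cuts, last bond first: C16=C17 (methylenation), C13–C16 (Michael), C12=C13 (aldol condensation), C6–C8 (lactone aldol), C9–C11 and C8–C14 (tethered radical cyclisation/allylation), C8=C9 (ring-closing olefination), C5–C10 (Mn(III) radical cyclisation of an acyclic β-keto ester).
3. Enabling feature: quaternary C10 lies between the oxidised carbons C1 and C20, so it is the α-carbon of a β-keto ester; its ring-A neighbour C5 carries oxidised C6, so C5=C6 can be an enol ether that accepts the C10 radical.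
4. Forward order: chain, then ring A, then the spiro-δ-lactone, then the cyclopentane, then ring C, then the acrylate.
5. Stereochemistry: C5/C10 from the chair transition state and an 8-phenylmenthyl ester; C1 by axial hydride delivery; C9 by delivery of C11 through a silicon tether on O1; C8 and C6 by the bridged aldol; C13 and C11 under thermodynamic control in the ring-C chair.

Key step: step 6

The 8-phenylmenthyl group is used as the enantiomer that directs C5–C10 bond formation to the face that gives the (1S,2R) ring-A ester 13.

**Step 1**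
Reactants: 1 isobutyraldehyde; 2 methyl acrylate
Product: 4 methyl 4,4-dimethyl-5-oxopentanoate, via pyrrolidine enamine 3 (not isolated)
Conditions: pyrrolidine, PhH, Dean–Stark; then 2, MeCN, reflux; then AcOH/H2O
Reagents that add atoms: water (O)
Why: Stork enamine Michael addition, in which the enamine β-carbon adds to the acrylate and hydrolysis returns the aldehyde, builds quaternary C4 with the C1–C3 chain.

**Step 2**
Reactants: 4 methyl 4,4-dimethyl-5-oxopentanoate; 5 (methoxymethyl)triphenylphosphonium chloride
Product: 6 methyl (E)-6-methoxy-4,4-dimethylhex-5-enoate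
Conditions: 5, KHMDS, THF, 0 °C; then 4, 0 °C to rt
Reagents that add atoms: none
Why: Wittig methoxymethylenation of a non-enolisable α-quaternary aldehyde, expected to favour the E enol ether for steric reasons, and any Z isomer converges in step 6 because C6 ends as a non-stereogenic acetal carbon.

**Step 3**
Reactants: 6 methyl (E)-6-methoxy-4,4-dimethylhex-5-enoate
Product: 7 (E)-6-methoxy-4,4-dimethylhex-5-enoic acid
Conditions: LiOH, THF/MeOH/H2O, rt; then cold dilute HCl to pH 5
Reagents that add atoms: lithium hydroxide ([Li+].[OH-])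
Why: Saponification, to which the enol ether is inert, followed by a brief cold acidification that should spare it.

**Step 4**
Reactants: 8 3-(benzyloxy)propanoic acid; 9 8-phenylmenthol (enantiomer chosen for the C5/C10 configuration of 13)
Product: 10 8-phenylmenthyl 3-(benzyloxy)propanoate
Conditions: DCC, DMAP (cat.), CH2Cl2, 0 °C to rt
Reagents that add atoms: none
Why: Steglich esterification of a secondary alcohol attaches the auxiliary to the unit that will supply C20, C10 and C9.

**Step 5**
Reactants: 7 (E)-6-methoxy-4,4-dimethylhex-5-enoic acid; 10 8-phenylmenthyl 3-(benzyloxy)propanoate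
Product: 12 8-phenylmenthyl (E)-2-(benzyloxymethyl)-8-methoxy-6,6-dimethyl-3-oxooct-7-enoate (both C10 epimers), via acyl imidazolide 11 (not isolated)
Conditions: 7, CDI, THF, rt; 10 (2 equiv), LDA, THF, −78 °C; combine at −78 °C; AcOH quench
Reagents that add atoms: none
Why: Claisen-type C-acylation of an ester lithium enolate by an acyl imidazolide installs the CH2OBn arm on carbon, avoiding the O-alkylation that chloromethyl ethers tend to give with β-keto ester enolates, and −78 °C should suppress β-elimination of benzyloxide.

**Step 6**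
Reactants: 12 8-phenylmenthyl (E)-2-(benzyloxymethyl)-8-methoxy-6,6-dimethyl-3-oxooct-7-enoate
Product: 13 8-phenylmenthyl (1S,2R)-1-(benzyloxymethyl)-2-(dimethoxymethyl)-3,3-dimethyl-6-oxocyclohexane-1-carboxylate (ester cis to the acetal carbon)
Conditions: Mn(OAc)3·2H2O (2.2 equiv), degassed MeOH, 45 °C
Reagents that add atoms: methanol (CO)
Why: Mn(III) forms the enolate of the β-keto ester and oxidises it to the electrophilic C10 radical, which adds to C5, the electron-rich β-carbon of the enol ether; the resulting α-methoxy C6 radical is oxidised by a second Mn(III) to the oxocarbenium ion and captured by methanol as the dimethyl acetal. The closest known reaction type is the Mn(III)-based oxidative free-radical cyclisation of unsaturated β-keto esters, with the oxidative termination known from Mn(III)- and Ce(IV)-mediated additions of 1,3-dicarbonyl radicals to enol ethers in alcohols. Ring A closes 6-exo-trig through a chair that the C4 gem-dimethyl group favours. At C5 the C6 substituent sits equatorial; at C10 the flat ester takes the axial site beside the axial C4 methyl and the bulkier CH2OBn arm the equatorial one, so the ester (future C20) ends cis to C6, while the absolute sense comes from the 8-phenylmenthyl group, whose phenyl ring covers one face of the radical. The step needs radical formation at C10 only, 6-exo and not 7-endo closure, and a single oxidation: C10–H is the only enolisable position, polarity matching sends the radical to C5, the quaternary C10 of the product cannot be re-oxidised, and methanol as solvent secures the acetal.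

**Step 7**
Reactants: 13 ring-A keto ester
Product: 14 ring-A diol (1-OH, C20H2OH and C6H(OMe)2 mutually cis; C9H2OBn trans to them)
Conditions: LiAlH4, THF, −20 °C to rt; Fieser work-up
Reagents that add atoms: none
Why: LiAlH4 reduction of ketone then ester, with hydride attacking C1 axially from the face opposite the axial C10 ester so that 1-OH is equatorial and cis to C20, and with release of auxiliary 9 for reuse.

**Step 8**
Reactants: 14 ring-A diol; 15 diethylphosphonoacetic acid
Product: 16 C20 diethylphosphonoacetate of 14
Conditions: DCC, DMAP (cat.), CH2Cl2, 0 °C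
Reagents that add atoms: none
Why: Carbodiimide esterification in which the primary C20 hydroxyl should react before the hindered secondary 1-OH.

**Step 9**
Reactants: 16 C20 phosphonoacetate
Product: 17 C9 primary alcohol (benzyl removed)
Conditions: H2 (1 atm), 10% Pd/C, EtOAc, rt
Reagents that add atoms: none
Why: Neutral hydrogenolysis of the benzyl ether leaves acetal and phosphonate untouched and avoids base-induced acyl migration between the C20 and C9 oxygens.

**Step 10**
Reactants: 17 C9 primary alcohol
Product: 18 C9 aldehyde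
Conditions: TEMPO (cat.), PhI(OAc)2, CH2Cl2, rt
Reagents that add atoms: none
Why: Oxoammonium (TEMPO) oxidation is selective for the primary alcohol over the secondary 1-OH, and the aldehyde on quaternary C10 cannot epimerise.

**Step 11**
Reactants: 18 C9 aldehyde
Product: 19 spiro-lactone 7-(dimethoxymethyl)-11-hydroxy-8,8-dimethyl-2-oxaspiro[5.5]undec-4-en-3-one (C8=C9; configuration of ring A as in 14)
Conditions: LiCl, i-Pr2NEt, MeCN, rt, high dilution
Reagents that add atoms: none
Why: Intramolecular Horner–Wadsworth–Emmons olefination under Masamune–Roush conditions closes the six-membered lactone, whose ring enforces the cis C8=C9 geometry.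

**Step 12**
Reactants: 19 spiro-lactone acetal
Product: 20 spiro-lactone C6 aldehyde
Conditions: 1 M aq. HCl, THF, rt
Reagents that add atoms: water (O)
Why: Acid hydrolysis of the dimethyl acetal, carried out before the acid-labile silicon tether is attached; C5 should hold because the equatorial formyl group is the thermodynamic arrangement.

**Step 13**
Reactants: 21 chlorodimethylvinylsilane
Product: 23 (1-bromovinyl)chlorodimethylsilane, via dibromide 22 (not isolated)
Conditions: Br2, CH2Cl2, −78 to 0 °C; then Et3N, reflux; distillation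
Reagents that add atoms: bromine (BrBr)
Why: Bromination and dehydrobromination of a vinylsilane, the standard access to 1-bromovinylsilanes, with a tertiary amine so that the Si–Cl bond is kept.

**Step 14**
Reactants: 20 spiro-lactone C6 aldehyde; 23 (1-bromovinyl)chlorodimethylsilane
Product: 24 1-O-[(1-bromovinyl)dimethylsilyl] ether of 20
Conditions: Et3N, DMAP (cat.), CH2Cl2, 0 °C; used crude
Reagents that add atoms: none
Why: Silylation of the only hydroxyl places the radical precursor on O1, on the lactone face where C11 must arrive.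

**Step 15**
Reactants: 24 bromovinylsilyl ether; 25 allyltributylstannane
Product: 26 cyclic siloxane lactone (C9–C11 bond formed with C11 cis to C1, exo-methylene C11=C12, allyl on C8, both C8 epimers, C6 aldehyde)
Conditions: 25 (4 equiv), AIBN (portions), PhH, 80 °C
Reagents that add atoms: none
Why: Silicon-tethered radical cyclisation followed by Keck allylation: the 1-silylvinyl radical adds 6-exo to C9, the β-carbon of the unsaturated lactone, and the tether from O1 fixes C9 with C11 cis to C1, after which the C8 radical is trapped by the allylstannane; the C8 configuration is erased in step 16.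

**Step 16**
Reactants: 26 cyclic siloxane lactone aldehyde
Product: 28 bridged lactone with cyclopentane closed (C6–C8 bond, C8 quaternary, 6-OTES exo, anti to the lactone bridge), via potassium aldolate 27 (not isolated)
Conditions: KHMDS, THF, −78 °C; then TESCl, −78 to 0 °C
Reagents that add atoms: chlorotriethylsilane (CC[Si](CC)(CC)Cl)
Why: Intramolecular lactone-enolate aldol (5-enolexo-exo-trig) in which the C8 enolate can reach C6 only on the C5 face, which fixes C8, and the aldehyde oxygen should turn away from the lactone bridge and the C4 methyl groups to give the exo 6-oxygen; silylation of the aldolate blocks retro-aldol and marks O6.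

**Step 17**
Reactants: 28 bridged siloxane lactone
Product: 29 C11 methyl ketone with free 1-OH
Conditions: 30% H2O2, KF, KHCO3, THF/MeOH, rt
Reagents that add atoms: hydrogen peroxide (OO)
Why: Tamao oxidation of the alkenyl(alkoxy)silane converts the C11–Si bond into the enol and hence the methyl ketone, and frees 1-OH with its configuration unchanged.

**Step 18**
Reactants: 29 hydroxy ketone
Product: 30 1-O-acetate
Conditions: Ac2O, DMAP, pyridine, rt
Reagents that add atoms: acetic anhydride (CC(=O)OC(C)=O)
Why: Acetylation of the only free hydroxyl puts the C1 acetate in place before O11 exists and while O6 is silylated.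

**Step 19**
Reactants: 30 acetate with C8 allyl group
Product: 31 keto aldehyde (C8–C14H2–C13HO)
Conditions: O3, CH2Cl2, −78 °C; then PPh3
Reagents that add atoms: ozone ([O-][O+]=O)
Why: Ozonolysis of the only alkene, with reductive work-up, gives the C13 aldehyde.

**Step 20**
Reactants: 31 keto aldehyde
Product: 32 ring-C enone (C11=O, C12=C13)
Conditions: piperidine, AcOH, toluene, 4 Å MS, 60 °C
Reagents that add atoms: none
Why: Intramolecular aldol condensation of a 1,5-keto aldehyde closes the six-membered ring through the methyl-side enamine, so the C9 stereocentre is not enolised.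

**Step 21**
Reactants: 32 ring-C enone; 33 tert-butyl methyl malonate
Product: 34 C13 Michael adduct (malonyl group equatorial, cis to C6 and trans to C7; both C16 epimers)
Conditions: 33 (1.5 equiv), DBU (cat.), MeCN, rt
Reagents that add atoms: none
Why: Reversible Michael addition of a malonate, in which approach syn to the axial C7 on C8 is blocked and the malonyl group settles equatorial on C13.

**Step 22**
Reactants: 34 C11 ketone
Product: 35 equatorial 11-alcohol (11-OH cis to H9 and to the C13 substituent)
Conditions: Shvo catalyst (3 mol%), i-PrOH/toluene, 80 °C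
Reagents that add atoms: none
Why: Reversible Ru-catalysed transfer hydrogenation equilibrates the carbinol to the equatorial 11-OH, because the axial epimer would be syn-diaxial to C7, whereas kinetic hydride delivery is expected from the open equatorial side and would give the wrong epimer.

**Step 23**
Reactants: 35 silyl ether tert-butyl ester
Product: 36 malonic half-acid with free 6-OH and 11-OH
Conditions: TFA/CH2Cl2/H2O (20:78:2), 0 °C to rt
Reagents that add atoms: none
Why: Acidolysis cleaves the tert-butyl ester and the TES ether together and spares the methyl ester, acetate and lactone.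

**Step 24**
Reactants: 36 malonic half-acid
Product: 37 target CNP0421185.1
Conditions: (CH2O)n, Et2NH, EtOAc, 70 °C
Reagents that add atoms: formaldehyde (C=O)
Why: Decarboxylative Mannich methylenation of a malonic half-ester forms the C16=C17 acrylate under mild amine conditions that the acetate, lactone and β-hydroxy lactone should tolerate.

**Compound list**

1 | isobutyraldehyde | CC(C)C=O | starting material
2 | methyl acrylate | C=CC(=O)OC | starting material
3 | 1-(2-methylprop-1-en-1-yl)pyrrolidine | CC(C)=CN1CCCC1 | intermediate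
4 | methyl 4,4-dimethyl-5-oxopentanoate | COC(=O)CCC(C)(C)C=O | intermediate
5 | (methoxymethyl)triphenylphosphonium chloride | [Cl-].COC[P+](c1ccccc1)(c1ccccc1)c1ccccc1 | starting material
6 | methyl (E)-6-methoxy-4,4-dimethylhex-5-enoate | COC(=O)CCC(C)(C)/C=C/OC | intermediate
7 | (E)-6-methoxy-4,4-dimethylhex-5-enoic acid | OC(=O)CCC(C)(C)/C=C/OC | intermediate
8 | 3-(benzyloxy)propanoic acid | OC(=O)CCOCc1ccccc1 | starting material
9 | enantiopure 8-phenylmenthol, 5-methyl-2-(2-phenylpropan-2-yl)cyclohexan-1-ol (the auxiliary is drawn without its stereodescriptors here and in 10, 12 and 13) | CC(C)(c1ccccc1)C1CCC(C)CC1O | starting material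
10 | 8-phenylmenthyl 3-(benzyloxy)propanoate | CC(C)(c1ccccc1)C1CCC(C)CC1OC(=O)CCOCc1ccccc1 | intermediate
11 | 1-[(E)-6-methoxy-4,4-dimethylhex-5-enoyl]imidazole | O=C(CCC(C)(C)/C=C/OC)n1ccnc1 | intermediate
12 | 8-phenylmenthyl (E)-2-(benzyloxymethyl)-8-methoxy-6,6-dimethyl-3-oxooct-7-enoate, both C10 epimers | CC(C)(c1ccccc1)C1CCC(C)CC1OC(=O)C(COCc1ccccc1)C(=O)CCC(C)(C)/C=C/OC | intermediate
13 | 8-phenylmenthyl (1S,2R)-1-(benzyloxymethyl)-2-(dimethoxymethyl)-3,3-dimethyl-6-oxocyclohexane-1-carboxylate | CC(C)(c1ccccc1)C1CCC(C)CC1OC(=O)[C@@]1(COCc2ccccc2)C(=O)CCC(C)(C)[C@H]1C(OC)OC | intermediate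
14 | 2-(benzyloxymethyl)-3-(dimethoxymethyl)-2-(hydroxymethyl)-4,4-dimethylcyclohexan-1-ol; 1-OH, CH2OH and CH(OMe)2 mutually cis | OC[C@@]1(COCc2ccccc2)[C@@H](O)CCC(C)(C)[C@H]1C(OC)OC | intermediate
15 | diethylphosphonoacetic acid | CCOP(=O)(OCC)CC(=O)O | starting material
16 | C20 diethylphosphonoacetate of 14 | CCOP(=O)(OCC)CC(=O)OC[C@@]1(COCc2ccccc2)[C@@H](O)CCC(C)(C)[C@H]1C(OC)OC | intermediate
17 | debenzylated phosphonoacetate (C9H2OH) | CCOP(=O)(OCC)CC(=O)OC[C@@]1(CO)[C@@H](O)CCC(C)(C)[C@H]1C(OC)OC | intermediate
18 | C9 aldehyde phosphonoacetate | CCOP(=O)(OCC)CC(=O)OC[C@@]1(C=O)[C@@H](O)CCC(C)(C)[C@H]1C(OC)OC | intermediate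
19 | 7-(dimethoxymethyl)-11-hydroxy-8,8-dimethyl-2-oxaspiro[5.5]undec-4-en-3-one (ring A as in 14) | O=C1OC[C@@]2(C=C1)[C@@H](O)CCC(C)(C)[C@H]2C(OC)OC | intermediate
20 | 11-hydroxy-8,8-dimethyl-3-oxo-2-oxaspiro[5.5]undec-4-ene-7-carbaldehyde | O=C1OC[C@@]2(C=C1)[C@@H](O)CCC(C)(C)[C@H]2C=O | intermediate
21 | chlorodimethylvinylsilane | C=C[Si](C)(C)Cl | starting material
22 | chloro(1,2-dibromoethyl)dimethylsilane | BrCC(Br)[Si](C)(C)Cl | intermediate
23 | (1-bromovinyl)chlorodimethylsilane | C=C(Br)[Si](C)(C)Cl | intermediate
24 | 1-O-[(1-bromovinyl)dimethylsilyl] ether of 20 | O=C1OC[C@@]2(C=C1)[C@@H](O[Si](C)(C)C(Br)=C)CCC(C)(C)[C@H]2C=O | intermediate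
25 | allyltributylstannane | C=CC[Sn](CCCC)(CCCC)CCCC | starting material
26 | cyclic siloxane lactone: O1–SiMe2–C11(=CH2)–C9 ring, C11 cis to C1 on the lactone, allyl on C8 (both epimers), C6 aldehyde | C=CCC1C(=O)OC[C@@]2([C@@H]1C(=C)[Si](C)(C)O3)[C@@H]3CCC(C)(C)[C@H]2C=O | intermediate
27 | potassium C6 alkoxide of the aldol adduct | C=C([Si]4(C)C)[C@@H]2[C@]3(CC=C)C(=O)OC[C@]21[C@@H](O4)CCC(C)(C)[C@H]1[C@@H]3[O-].[K+] | intermediate
28 | bridged lactone with cyclopentane C5–C6–C8–C9–C10, 6-OTES exo, C8 allyl, siloxane ring O1–Si–C11 | C=C([Si]4(C)C)[C@@H]2[C@]3(CC=C)C(=O)OC[C@]21[C@@H](O4)CCC(C)(C)[C@H]1[C@@H]3O[Si](CC)(CC)CC | intermediate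
29 | C9 acetyl (C11 ketone), 1-OH, 6-OTES, C8 allyl bridged lactone | CC(=O)[C@@H]2[C@]3(CC=C)C(=O)OC[C@]21[C@@H](O)CCC(C)(C)[C@H]1[C@@H]3O[Si](CC)(CC)CC | intermediate
30 | 1-O-acetate of 29 | CC(=O)[C@@H]2[C@]3(CC=C)C(=O)OC[C@]21[C@@H](OC(C)=O)CCC(C)(C)[C@H]1[C@@H]3O[Si](CC)(CC)CC | intermediate
31 | keto aldehyde (C8–CH2–CHO) | CC(=O)[C@@H]2[C@]3(CC=O)C(=O)OC[C@]21[C@@H](OC(C)=O)CCC(C)(C)[C@H]1[C@@H]3O[Si](CC)(CC)CC | intermediate
32 | tetracyclic ring-C enone (C11=O, C12=C13), 1-OAc, 6-OTES | C1=CC(=O)[C@@H]2[C@]3(C1)C(=O)OC[C@]21[C@@H](OC(C)=O)CCC(C)(C)[C@H]1[C@@H]3O[Si](CC)(CC)CC | intermediate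
33 | tert-butyl methyl malonate | COC(=O)CC(=O)OC(C)(C)C | starting material
34 | C13 malonate adduct, C11 ketone (both C16 epimers) | COC(=O)C(C(=O)OC(C)(C)C)[C@@H]1CC(=O)[C@@H]2[C@]3(C1)C(=O)OC[C@]21[C@@H](OC(C)=O)CCC(C)(C)[C@H]1[C@@H]3O[Si](CC)(CC)CC | intermediate
35 | C13 malonate, equatorial 11-OH, 6-OTES (both C16 epimers) | COC(=O)C(C(=O)OC(C)(C)C)[C@@H]1C[C@H](O)[C@@H]2[C@]3(C1)C(=O)OC[C@]21[C@@H](OC(C)=O)CCC(C)(C)[C@H]1[C@@H]3O[Si](CC)(CC)CC | intermediate
36 | malonic half-acid (methyl ester) with free 6-OH and 11-OH (both C16 epimers) | COC(=O)C(C(=O)O)[C@@H]1C[C@H](O)[C@@H]2[C@]3(C1)C(=O)OC[C@]21[C@@H](OC(C)=O)CCC(C)(C)[C@H]1[C@@H]3O | intermediate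
37 | CNP0421185.1 | C=C(C(=O)OC)[C@@H]1C[C@H](O)[C@@H]2[C@]3(C1)C(=O)OC[C@]21[C@@H](OC(C)=O)CCC(C)(C)[C@H]1[C@@H]3O | target

**Totals**

Total step count: 24 (22 in the main line, plus steps 4 and 13 as side steps).
Longest linear sequence: 22 steps (1–3, 5–12, 14–24).

**Steps most likely to fail**

Step 6. The ester auxiliary may discriminate poorly between the two faces of the C10 radical, giving a mixture of auxiliary diastereomers that is hard to separate, while the chair still controls the relative configuration of C5 and C10. The fallback takes the absolute configuration from a resolution. It sets out from acid 7: its imidazolide 11 acylates the lithium enolate of commercial methyl 3-(benzyloxy)propanoate to give methyl (E)-2-(benzyloxymethyl)-8-methoxy-6,6-dimethyl-3-oxooct-7-enoate F1. The same Mn(OAc)3/MeOH cyclisation gives the racemic ring-A keto ester F2, and LiAlH4 gives the racemic diol F3. F3 is separated by preparative chromatography on a chiral stationary phase, and the enantiomer that is identical with 14 re-enters the route at 14.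

Step 15. The vinyl radical may be intercepted by the stannane before it closes the ring, or the C8 radical may be lost by reduction or by reversible addition to the free aldehyde before it is allylated. The fallback separates the two bond formations and keeps the acetal until they are done. It sets out from 19: silylation with 23 gives the bromovinylsilyl ether F4, and Bu3SnH/AIBN closes the siloxane ring 6-exo to give the C8-unsubstituted lactone acetal F5. LDA and allyl bromide at −78 °C give the C8-allyl lactone acetal F6, and a non-aqueous transacetalisation (cat. I2, acetone) frees the aldehyde. The fallback comes back at 26.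

Step 22. Hydrogen transfer at the hindered C11 ketone may be slow or the equilibration incomplete, leaving the axial 11-epimer. The fallback uses kinetic reduction and inversion. It sets out from 34: K-Selectride at −78 °C delivers hydride from the open equatorial side to give the axial 11-epi alcohol F7. Mitsunobu reaction with chloroacetic acid (PPh3, DIAD) inverts C11 to the equatorial chloroacetate F8. Thiourea with NaHCO3 in EtOH removes the chloroacetyl group without touching the C1 acetate, and the fallback comes back at 35.

**Further compounds**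

F1 | step 6 | methyl (E)-2-(benzyloxymethyl)-8-methoxy-6,6-dimethyl-3-oxooct-7-enoate | COC(=O)C(COCc1ccccc1)C(=O)CCC(C)(C)/C=C/OC
F2 | step 6 | racemic methyl 1-(benzyloxymethyl)-2-(dimethoxymethyl)-3,3-dimethyl-6-oxocyclohexane-1-carboxylate, ester cis to the acetal carbon (one enantiomer drawn) | COC(=O)[C@@]1(COCc2ccccc2)C(=O)CCC(C)(C)[C@H]1C(OC)OC
F3 | step 6 | racemic diol, racemate of 14 (one enantiomer drawn) | OC[C@@]1(COCc2ccccc2)[C@@H](O)CCC(C)(C)[C@H]1C(OC)OC
F4 | step 15 | 1-O-[(1-bromovinyl)dimethylsilyl] ether of 19 | O=C1OC[C@@]2(C=C1)[C@@H](O[Si](C)(C)C(Br)=C)CCC(C)(C)[C@H]2C(OC)OC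
F5 | step 15 | cyclic siloxane lactone acetal with C8H2 | C1C(=O)OC[C@@]2([C@@H]1C(=C)[Si](C)(C)O3)[C@@H]3CCC(C)(C)[C@H]2C(OC)OC
F6 | step 15 | cyclic siloxane lactone acetal with allyl on C8 (both C8 epimers) | C=CCC1C(=O)OC[C@@]2([C@@H]1C(=C)[Si](C)(C)O3)[C@@H]3CCC(C)(C)[C@H]2C(OC)OC
F7 | step 22 | 11-epi (axial) alcohol of 35 | COC(=O)C(C(=O)OC(C)(C)C)[C@@H]1C[C@@H](O)[C@@H]2[C@]3(C1)C(=O)OC[C@]21[C@@H](OC(C)=O)CCC(C)(C)[C@H]1[C@@H]3O[Si](CC)(CC)CC
F8 | step 22 | 11-O-chloroacetate of 35 | COC(=O)C(C(=O)OC(C)(C)C)[C@@H]1C[C@H](OC(=O)CCl)[C@@H]2[C@]3(C1)C(=O)OC[C@]21[C@@H](OC(C)=O)CCC(C)(C)[C@H]1[C@@H]3O[Si](CC)(CC)CC
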